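C5'–C10' of the side chain is the array CH2–CH(OH)–CH2–CH(OH)–CH=CH(Ph) with syn hydroxyls on C6' and C8'. With C10' at the aldehyde level this is a 6-substituted 3,5-dihydroxyhexanal, the open form of a 2,4-dideoxyhexopyranose ring (C6'–O–C10'), which an acetaldehyde-dependent aldolase builds from two-carbon units.
Retrosynthetic cuts, in order: C1'=C2' (cross-metathesis, releasing a vinyl dihydropyranone), the C4' carbinol back to a ketone, C4'–C5' (acyl anion plus oxirane), C10'–phenyl, then C8'–C9' and C6'–C7' (two aldol bonds).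
Forward: the tetrahydropyran lactol ring forms in step 1 and is exchanged for a dioxane acetal in step 3. Phenyl is then placed on C10', the C5'–C6' oxirane is closed and opened by a dithiane anion, and C4' is reduced. The dihydropyranone ring is made separately by ring-closing metathesis and joined last.
Stereochemistry: C6' and C8' come from the enzyme, C4' from a hydroxyl-directed anti reduction relayed from C6', and C6 from a pinene-derived allylborane. The E-alkenes come from syn β-hydride elimination (C9'=C10') and thermodynamic metathesis control (C1'=C2').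

Key step: step 1

Assumption: C2–C6 are the lactone ring atoms and C1'–C10' the side chain counted from C6 to the phenyl-bearing carbon. Lactol 5 is taken as an anomer mixture, which has no consequence because C10' ends trigonal.

Step 1
Reactants: 1 chloroacetaldehyde; 2 acetaldehyde (two equivalents)
Product: 5 (4R,6S)-6-(chloromethyl)tetrahydro-2H-pyran-2,4-diol, via (S)-4-chloro-3-hydroxybutanal 3 (not isolated), via (3R,5S)-6-chloro-3,5-dihydroxyhexanal 4 (not isolated)
Conditions: 2-deoxy-D-ribose-5-phosphate aldolase (E. coli, cell-free extract), 1 and 2 (2.2 equiv) fed slowly, aq. NaHCO3 buffer pH 7.2, 25 °C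
Reagents that add atoms: none
Why: The active-site lysine condenses with acetaldehyde to an enamine that adds to the carbonyl of 1 (C6'–C7' bond) to give 3, and 3 is taken up again as acceptor so that a second enamine addition (C8'–C9' bond) gives 4. This is the established sequential aldol reaction of deoxyribose-phosphate aldolase with α-substituted acetaldehydes. Aldehyde 4 closes by 6-exo-trig attack of the C6' hydroxyl on the C10' carbonyl to the tetrahydropyran lactol 5. Both carbinol centres are fixed by the enzyme pocket, which offers the same face of each acceptor carbonyl to the enamine, so that C6' is S and C8' is R in 5 and the two oxygens are syn; only the anomeric centre is uncontrolled and it is erased in step 2. The step needs acceptor selectivity (1 before 2) and a stop after two additions: the chlorine makes 1 the more electrophilic acceptor, slow feeding keeps free 2 low, and the lactol has no free carbonyl and so leaves the cycle.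

Step 2
Reactants: 5 (4R,6S)-6-(chloromethyl)tetrahydro-2H-pyran-2,4-diol
Product: 6 (4R,6S)-6-(chloromethyl)-4-hydroxytetrahydro-2H-pyran-2-one
Conditions: aq. NaOCl (1.1 equiv), AcOH, 20 °C
Reagents that add atoms: none
Why: Lactol-to-lactone oxidation by hypochlorous acid made in the flask; the hemiacetal C–H at C10' is oxidised much faster than the isolated C8' carbinol when the oxidant is held near one equivalent, and no stereocentre is involved.

Step 3
Reactants: 6 (4R,6S)-6-(chloromethyl)-4-hydroxytetrahydro-2H-pyran-2-one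
Product: 8 methyl 2-[(4R,6S)-6-(chloromethyl)-2,2-dimethyl-1,3-dioxan-4-yl]acetate, via methyl (3R,5S)-6-chloro-3,5-dihydroxyhexanoate 7 (not isolated)
Conditions: Me2C(OMe)2, MeOH (cat.), p-TsOH·H2O (cat.), rt
Reagents that add atoms: 2,2-dimethoxypropane, COC(C)(C)OC
Why: Acid-catalysed lactone methanolysis coupled to transacetalisation; methanol released from the reagent opens the ring to 7, and the syn 1,3-diol is trapped at once as a chair dioxane with both side chains equatorial, which pulls the equilibrium to the open-chain ester.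

Step 4
Reactants: 8 methyl 2-[(4R,6S)-6-(chloromethyl)-2,2-dimethyl-1,3-dioxan-4-yl]acetate
Product: 9 2-[(4R,6S)-6-(chloromethyl)-2,2-dimethyl-1,3-dioxan-4-yl]acetaldehyde
Conditions: iBu2AlH (1.05 equiv), toluene, −78 °C; then MeOH, aq. potassium sodium tartrate
Reagents that add atoms: none
Why: Partial ester reduction; the tetrahedral aluminium hemiacetal persists at −78 °C and releases the aldehyde only on work-up, while the primary chloride and the acetal are inert.

Step 5
Reactants: 9 2-[(4R,6S)-6-(chloromethyl)-2,2-dimethyl-1,3-dioxan-4-yl]acetaldehyde; 10 bromobenzene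
Product: 13 (4S,6R)-4-(chloromethyl)-2,2-dimethyl-6-[(E)-2-phenylethenyl]-1,3-dioxane, via aldehyde N-tosylhydrazone 11 (not isolated), via diazoalkane 12 (not isolated)
Conditions: TsNHNH2 (1.05 equiv), 1,4-dioxane, 50 °C; then 10 (1.1 equiv), Pd2(dba)3 (2 mol%), XPhos (8 mol%), LiOtBu (3 equiv), 90 °C
Reagents that add atoms: p-toluenesulfonyl hydrazide, Cc1ccc(cc1)S(=O)(=O)NN (its atoms stay only in 11 and 12)
Why: Barluenga–Valdés coupling of an aldehyde tosylhydrazone with an aryl bromide; base converts 11 into diazoalkane 12, the phenylpalladium bromide formed from 10 and zerovalent palladium takes it up as a carbene, phenyl migrates to C10', and syn β-hydride elimination from C9' gives the E-styrene without touching C8'.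

Step 6
Reactants: 13 (4S,6R)-4-(chloromethyl)-2,2-dimethyl-6-[(E)-2-phenylethenyl]-1,3-dioxane
Product: 15 (2R,3E)-1-[(2S)-oxiran-2-yl]-4-phenylbut-3-en-2-ol, via (2S,4R,5E)-1-chloro-6-phenylhex-5-ene-2,4-diol 14 (not isolated)
Conditions: camphorsulfonic acid (10 mol%), MeOH, 0 °C to rt; then K2CO3 (2 equiv), rt
Reagents that add atoms: none
Why: Mild acid transacetalisation frees the diol without ionising the cinnamyl-type C8' carbinol, and carbonate then closes the chlorohydrin by intramolecular Williamson displacement (3-exo-tet) at C5', so the C6'–O bond and its configuration are retained.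

Step 7
Reactants: 16 1,3-dithiane; 17 allyl bromide
Product: 19 2-(prop-2-en-1-yl)-1,3-dithiane, via 2-lithio-1,3-dithiane 18 (not isolated)
Conditions: n-BuLi, THF, −30 °C; then 17, −78 °C to rt
Reagents that add atoms: n-butyllithium, [Li]CCCC (lithium stays only in 18)
Why: Corey–Seebach alkylation; the sulfur-stabilised carbanion displaces the reactive allylic bromide in an SN2 reaction.

Step 8
Reactants: 15 (2R,3E)-1-[(2S)-oxiran-2-yl]-4-phenylbut-3-en-2-ol; 19 2-(prop-2-en-1-yl)-1,3-dithiane
Product: 21 (1E,3R,5S)-1-phenyl-6-[2-(prop-2-en-1-yl)-1,3-dithian-2-yl]hex-1-ene-3,5-diol, via 2-allyl-2-lithio-1,3-dithiane 20 (not isolated)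
Conditions: 19 (2.6 equiv), n-BuLi (2.5 equiv), THF, −20 °C; then 15, DMPU, −78 to 0 °C; then H2O
Reagents that add atoms: n-butyllithium, [Li]CCCC (lithium stays only in 20)
Why: Dithiane umpolung with epoxide opening; the first equivalent of 20 only deprotonates the C8' hydroxyl and the next attacks the unhindered C5' terminus by SN2 to form C4'–C5', while keeping 19 in slight excess over n-BuLi leaves no alkyllithium to add to the styrene, and no stereocentre is touched.

Step 9
Reactants: 21 (1E,3R,5S)-1-phenyl-6-[2-(prop-2-en-1-yl)-1,3-dithian-2-yl]hex-1-ene-3,5-diol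
Product: 22 (6S,8R,9E)-6,8-dihydroxy-10-phenyldeca-1,9-dien-4-one
Conditions: MeI (10 equiv), CaCO3 (5 equiv), MeCN/H2O 9:1, rt to 40 °C
Reagents that add atoms: water, O
Why: Alkylative dithiane hydrolysis (S-methylation, then attack of water); the carbonate buffer keeps the medium near neutral so that the β-hydroxy, β',γ'-unsaturated ketone should neither conjugate nor dehydrate, and the reagent leaves the alkenes alone where halonium or mercury reagents might not.

Step 10
Reactants: 22 (6S,8R,9E)-6,8-dihydroxy-10-phenyldeca-1,9-dien-4-one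
Product: 23 (1E,3R,5R,7S)-1-phenyldeca-1,9-diene-3,5,7-triol
Conditions: Me4NBH(OAc)3 (6 equiv), MeCN/AcOH 1:1, −30 °C; then aq. potassium sodium tartrate
Reagents that add atoms: none
Why: Evans–Saksena reduction; the C6' hydroxyl displaces an acetate on boron and hydride is delivered within a chair-like six-membered transition state, giving the 1,3-anti C4'/C6' diol (4'S), while the C8' hydroxyl is too remote to deliver hydride and can mask the ketone only reversibly as a hemiketal.

Step 11
Reactants: 24 acrolein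
Product: 26 (3R)-hexa-1,5-dien-3-ol, via diisopinocampheylborinate ester 25 (not isolated)
Conditions: (+)-Ipc2B(allyl), Et2O/pentane, −78 °C; then 3 M NaOH, 30% H2O2, 0 °C to rt
Reagents that add atoms: (+)-B-allyldiisopinocampheylborane (from (−)-α-pinene), C=CCB([C@H]1C[C@H]2C[C@@H]([C@@H]1C)C2(C)C)[C@H]1C[C@H]2C[C@@H]([C@@H]1C)C2(C)C
Why: Brown allylboration through a closed chair transition state; the isopinocampheyl groups derived from (−)-α-pinene direct the allyl group to the aldehyde face that gives the R carbinol, the future C6.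

Step 12
Reactants: 26 (3R)-hexa-1,5-dien-3-ol; 27 acryloyl chloride
Product: 28 (3R)-hexa-1,5-dien-3-yl prop-2-enoate
Conditions: Et3N, DMAP (cat.), CH2Cl2, 0 °C
Reagents that add atoms: none
Why: O-acylation of a secondary alcohol with an acid chloride and an amine base, which does not break the C–O bond at the stereocentre.

Step 13
Reactants: 28 (3R)-hexa-1,5-dien-3-yl prop-2-enoate
Product: 29 (6R)-6-ethenyl-5,6-dihydro-2H-pyran-2-one
Conditions: first-generation Grubbs catalyst RuCl2(PCy3)2(=CHPh) (5 mol%), Ti(OiPr)4 (0.3 equiv), CH2Cl2 (dilute), 40 °C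
Reagents that add atoms: none
Why: Ring-closing metathesis; the alkylidene loads on the unhindered allyl terminus and closes on the acrylate to the six-membered enoate, whereas the branched vinyl group could only give a strained butenolide and so remains as the handle for step 14.

Step 14
Reactants: 23 (1E,3R,5R,7S)-1-phenyldeca-1,9-diene-3,5,7-triol; 29 (6R)-6-ethenyl-5,6-dihydro-2H-pyran-2-one
Product: 30 (6R)-6-[(1E,4S,6R,8R,9E)-4,6,8-trihydroxy-10-phenyldeca-1,9-dien-1-yl]-5,6-dihydro-2H-pyran-2-one
Conditions: 29 (3 equiv), second-generation Hoveyda–Grubbs catalyst RuCl2(H2IMes)(=CH-C6H4-2-OiPr) (10 mol%), 1,4-benzoquinone (10 mol%), CH2Cl2, 40 °C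
Reagents that add atoms: none
Why: Olefin cross-metathesis; the unhindered homoallylic terminus of 23 reacts fast while the branched allylic-ester alkene of 29 homodimerises slowly, a pairing that favours the cross product, the E geometry follows from thermodynamic control, and the 1,2-disubstituted styryl and ring enoate double bonds are far less reactive toward the catalyst.

Compound list
1 | chloroacetaldehyde | O=CCCl | starting material
2 | acetaldehyde | CC=O | starting material
3 | (S)-4-chloro-3-hydroxybutanal | O=CC[C@H](O)CCl | intermediate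
4 | (3R,5S)-6-chloro-3,5-dihydroxyhexanal | O=CC[C@H](O)C[C@H](O)CCl | intermediate
5 | (4R,6S)-6-(chloromethyl)tetrahydro-2H-pyran-2,4-diol (anomer mixture) | OC1C[C@H](O)C[C@@H](CCl)O1 | intermediate
6 | (4R,6S)-6-(chloromethyl)-4-hydroxytetrahydro-2H-pyran-2-one | O=C1C[C@H](O)C[C@@H](CCl)O1 | intermediate
7 | methyl (3R,5S)-6-chloro-3,5-dihydroxyhexanoate | COC(=O)C[C@H](O)C[C@H](O)CCl | intermediate
8 | methyl 2-[(4R,6S)-6-(chloromethyl)-2,2-dimethyl-1,3-dioxan-4-yl]acetate | COC(=O)C[C@H]1C[C@@H](CCl)OC(C)(C)O1 | intermediate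
9 | 2-[(4R,6S)-6-(chloromethyl)-2,2-dimethyl-1,3-dioxan-4-yl]acetaldehyde | O=CC[C@H]1C[C@@H](CCl)OC(C)(C)O1 | intermediate
10 | bromobenzene | Brc1ccccc1 | starting material
11 | (E)-N-tosylhydrazone of aldehyde 9 | Cc1ccc(cc1)S(=O)(=O)N/N=C/C[C@H]1C[C@@H](CCl)OC(C)(C)O1 | intermediate
12 | (4S,6S)-4-(chloromethyl)-6-(2-diazoethyl)-2,2-dimethyl-1,3-dioxane | [N-]=[N+]=CC[C@H]1C[C@@H](CCl)OC(C)(C)O1 | intermediate
13 | (4S,6R)-4-(chloromethyl)-2,2-dimethyl-6-[(E)-2-phenylethenyl]-1,3-dioxane | c1ccccc1/C=C/[C@H]2C[C@@H](CCl)OC(C)(C)O2 | intermediate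
14 | (2S,4R,5E)-1-chloro-6-phenylhex-5-ene-2,4-diol | ClC[C@@H](O)C[C@@H](O)/C=C/c1ccccc1 | intermediate
15 | (2R,3E)-1-[(2S)-oxiran-2-yl]-4-phenylbut-3-en-2-ol | C1O[C@H]1C[C@@H](O)/C=C/c2ccccc2 | intermediate
16 | 1,3-dithiane | C1CSCSC1 | starting material
17 | allyl bromide | C=CCBr | starting material
18 | 2-lithio-1,3-dithiane | [Li]C1SCCCS1 | intermediate
19 | 2-(prop-2-en-1-yl)-1,3-dithiane | C=CCC1SCCCS1 | intermediate
20 | 2-allyl-2-lithio-1,3-dithiane | [Li]C1(CC=C)SCCCS1 | intermediate
21 | (1E,3R,5S)-1-phenyl-6-[2-(prop-2-en-1-yl)-1,3-dithian-2-yl]hex-1-ene-3,5-diol | C=CCC1(C[C@@H](O)C[C@@H](O)/C=C/c2ccccc2)SCCCS1 | intermediate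
22 | (6S,8R,9E)-6,8-dihydroxy-10-phenyldeca-1,9-dien-4-one | C=CCC(=O)C[C@@H](O)C[C@@H](O)/C=C/c1ccccc1 | intermediate
23 | (1E,3R,5R,7S)-1-phenyldeca-1,9-diene-3,5,7-triol | C=CC[C@H](O)C[C@@H](O)C[C@@H](O)/C=C/c1ccccc1 | intermediate
24 | acrolein | C=CC=O | starting material
25 | (3R)-hexa-1,5-dien-3-yl diisopinocampheylborinate (Ipc groups from (−)-α-pinene) | C=CC[C@H](C=C)OB([C@H]1C[C@H]2C[C@@H]([C@@H]1C)C2(C)C)[C@H]1C[C@H]2C[C@@H]([C@@H]1C)C2(C)C | intermediate
26 | (3R)-hexa-1,5-dien-3-ol | C=CC[C@H](C=C)O | intermediate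
27 | acryloyl chloride | C=CC(=O)Cl | starting material
28 | (3R)-hexa-1,5-dien-3-yl prop-2-enoate | C=CC[C@H](C=C)OC(=O)C=C | intermediate
29 | (6R)-6-ethenyl-5,6-dihydro-2H-pyran-2-one | O=C1C=CC[C@H](C=C)O1 | intermediate
30 | (6R)-6-[(1E,4S,6R,8R,9E)-4,6,8-trihydroxy-10-phenyldeca-1,9-dien-1-yl]-5,6-dihydro-2H-pyran-2-one | O=C1C=CC[C@H](/C=C/C[C@H](O)C[C@@H](O)C[C@@H](O)/C=C/c2ccccc2)O1 | target

Total step count: 14.
Longest linear sequence: 10 steps (steps 1–6, 8–10 and 14). Step 7 and steps 11–13 are side branches.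

Steps most likely to fail

**Step 5.** The hot alkoxide may strip HCl from the chloromethyl group. The diazoalkane may also collapse by 1,2-hydride shift or azine formation before palladium captures it.
The fallback sets out from 9 and forms the C10'–phenyl bond by carbonyl addition. Phenylmagnesium bromide (from 10 and magnesium in THF) is added at −78 °C to give 2-[(4S,6S)-6-(chloromethyl)-2,2-dimethyl-1,3-dioxan-4-yl]-1-phenylethan-1-ol F1 as an epimer mixture at C10'. Martin sulfurane, Ph2S[OC(CF3)2Ph]2, in CH2Cl2 at rt then dehydrates the benzylic alcohol toward C9' under non-acidic conditions. The route is rejoined at 13.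

**Step 9.** During unmasking the terminal double bond may migrate into conjugation with the new ketone, or the C6' hydroxyl may be lost by β-elimination.
The fallback sets out from 15 and sets C4' by reagent-controlled allylation of an aldehyde instead.
- 2-Lithio-1,3-dithiane 18 (2.5 equiv, from 16) opens the epoxide to (1E,3R,5S)-6-(1,3-dithian-2-yl)-1-phenylhex-1-ene-3,5-diol F2.
- 2,2-Dimethoxypropane with PPTS gives the syn acetonide 2-{[(4S,6R)-2,2-dimethyl-6-[(E)-2-phenylethenyl]-1,3-dioxan-4-yl]methyl}-1,3-dithiane F3.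
- MeI and CaCO3 in aqueous MeCN free 2-[(4S,6R)-2,2-dimethyl-6-[(E)-2-phenylethenyl]-1,3-dioxan-4-yl]acetaldehyde F4, which carries no alkene that could migrate.
- (−)-B-Allyldiisopinocampheylborane (from (+)-α-pinene) in Et2O at −78 °C, followed by NaOH and H2O2, gives (2S)-1-[(4R,6R)-2,2-dimethyl-6-[(E)-2-phenylethenyl]-1,3-dioxan-4-yl]pent-4-en-2-ol F5.
- Camphorsulfonic acid in MeOH removes the acetal, and the route is rejoined at 23.

**Step 14.** Slow turnover of the branched, ester-bearing vinyl group may let homodimerisation of 23 and ruthenium hydride isomerisation of the allylic alcohol compete. Long exposure may also draw the styryl double bond into alkylidene exchange.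
The fallback sets out from 23 and builds the lactone ring on the chain.
- Et3SiCl and imidazole give (1E,3R,5R,7S)-1-phenyl-3,5,7-tris(triethylsilyloxy)deca-1,9-diene F6.
- A short cross-metathesis with the fast partner crotonaldehyde, using the second-generation Grubbs catalyst RuCl2(PCy3)(H2IMes)(=CHPh), gives (2E,5S,7R,9R,10E)-11-phenyl-5,7,9-tris(triethylsilyloxy)undeca-2,10-dienal F7.
- (+)-B-Allyldiisopinocampheylborane sets C6 and gives (4R,5E,8S,10R,12R,13E)-14-phenyl-8,10,12-tris(triethylsilyloxy)tetradeca-1,5,13-trien-4-ol F8.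
- 27 with Et3N gives the corresponding prop-2-enoate ester F9.
- The first-generation Grubbs catalyst RuCl2(PCy3)2(=CHPh), which ignores internal alkenes, closes (6R)-6-[(1E,4S,6R,8R,9E)-10-phenyl-4,6,8-tris(triethylsilyloxy)deca-1,9-dien-1-yl]-5,6-dihydro-2H-pyran-2-one F10.
- HF·pyridine in THF removes the silyl groups, and the route is rejoined at 30.

Further compounds
F1 | step 5 | 2-[(4S,6S)-6-(chloromethyl)-2,2-dimethyl-1,3-dioxan-4-yl]-1-phenylethan-1-ol (both C10' epimers) | OC(C[C@H]1C[C@@H](CCl)OC(C)(C)O1)c1ccccc1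
F2 | step 9 | (1E,3R,5S)-6-(1,3-dithian-2-yl)-1-phenylhex-1-ene-3,5-diol | S1CCCSC1C[C@@H](O)C[C@@H](O)/C=C/c1ccccc1
F3 | step 9 | 2-{[(4S,6R)-2,2-dimethyl-6-[(E)-2-phenylethenyl]-1,3-dioxan-4-yl]methyl}-1,3-dithiane | S1CCCSC1C[C@@H]2C[C@H](/C=C/c3ccccc3)OC(C)(C)O2
F4 | step 9 | 2-[(4S,6R)-2,2-dimethyl-6-[(E)-2-phenylethenyl]-1,3-dioxan-4-yl]acetaldehyde | O=CC[C@@H]2C[C@H](/C=C/c3ccccc3)OC(C)(C)O2
F5 | step 9 | (2S)-1-[(4R,6R)-2,2-dimethyl-6-[(E)-2-phenylethenyl]-1,3-dioxan-4-yl]pent-4-en-2-ol | C=CC[C@H](O)C[C@@H]2C[C@H](/C=C/c3ccccc3)OC(C)(C)O2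
F6 | step 14 | (1E,3R,5R,7S)-1-phenyl-3,5,7-tris(triethylsilyloxy)deca-1,9-diene | C=CC[C@H](O[Si](CC)(CC)CC)C[C@@H](O[Si](CC)(CC)CC)C[C@@H](O[Si](CC)(CC)CC)/C=C/c1ccccc1
F7 | step 14 | (2E,5S,7R,9R,10E)-11-phenyl-5,7,9-tris(triethylsilyloxy)undeca-2,10-dienal | O=C/C=C/C[C@H](O[Si](CC)(CC)CC)C[C@@H](O[Si](CC)(CC)CC)C[C@@H](O[Si](CC)(CC)CC)/C=C/c1ccccc1
F8 | step 14 | (4R,5E,8S,10R,12R,13E)-14-phenyl-8,10,12-tris(triethylsilyloxy)tetradeca-1,5,13-trien-4-ol | C=CC[C@H](/C=C/C[C@H](O[Si](CC)(CC)CC)C[C@@H](O[Si](CC)(CC)CC)C[C@@H](O[Si](CC)(CC)CC)/C=C/c1ccccc1)O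
F9 | step 14 | (4R,5E,8S,10R,12R,13E)-14-phenyl-8,10,12-tris(triethylsilyloxy)tetradeca-1,5,13-trien-4-yl prop-2-enoate | C=CC[C@H](/C=C/C[C@H](O[Si](CC)(CC)CC)C[C@@H](O[Si](CC)(CC)CC)C[C@@H](O[Si](CC)(CC)CC)/C=C/c1ccccc1)OC(=O)C=C
F10 | step 14 | (6R)-6-[(1E,4S,6R,8R,9E)-10-phenyl-4,6,8-tris(triethylsilyloxy)deca-1,9-dien-1-yl]-5,6-dihydro-2H-pyran-2-one | O=C1C=CC[C@H](/C=C/C[C@H](O[Si](CC)(CC)CC)C[C@@H](O[Si](CC)(CC)CC)C[C@@H](O[Si](CC)(CC)CC)/C=C/c2ccccc2)O1
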